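**Plan**

1. Retrosynthesis: the catechol is unmasked last, the chromene C3=C4 bond is traced back to a chroman-4-one, and the CMe2 carbon of the cyclobutane to a cyclobutanone carbonyl.
2. The cyclobutane is then cut at two bonds at once: benzylic ring-fusion carbon to aryl-bearing carbon, and homobenzylic ring-fusion carbon to carbonyl carbon. This leaves an indene and an arylacetamide-derived keteniminium.
3. Enabling feature: in the four-membered ring the catechol-bearing CH sits on the benzylic ring-fusion carbon and the CMe2 carbon on the homobenzylic one. This is the orientation in which an electrophilic aryl ketene equivalent adds across the styrenic C=C of an indene fused to ring A.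
4. Forward order: the pyranone ring is built on phloroglucinol, then the cyclopentene ring (Claisen rearrangement, vinylation, ring-closing metathesis), then the cyclobutane by [2+2], then CMe2, chromene and desilylation.
5. Stereochemistry: the four/five ring fusion can only be cis; its absolute sense comes from the C2-symmetric (2R,5R)-2,5-dimethylpyrrolidine on the keteniminium; the aryl-bearing centre is set by base equilibration to the convex face.
6. The catechol is carried as its bis(tert-butyldimethylsilyl) (TBS) ether, which survives the hydrogenolysis that creates the CMe2 group and is removed without touching the chromene.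

Key step: step 10

Assumption: the (2R,5R)-auxiliary is taken to favour the indene face that leads to the (S)-homobenzylic/(R)-benzylic ring fusion; should the sense of induction prove opposite, the (2S,5S)-amine is used with no other change.

Notation: in the cyclobutane, C-a is the homobenzylic ring-fusion CH (bonded to the indane CH2), C-b the benzylic ring-fusion CH (bonded to ring A), C-c the aryl-bearing CH and C-d the fourth carbon (C=O, later CMe2). Chromanone locants (C2 to C8a) are used for the pyran-fused ring A throughout.

**Route**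

Step 1
Reactants: 1 phloroglucinol; 2 3,3-dimethylacrylic acid
Product: 3 5,7-dihydroxy-2,2-dimethylchroman-4-one
Conditions: P2O5, MeSO3H, 70 °C
Reagents that add atoms: none
Why: Friedel–Crafts acylation of the symmetrical triphenol by the activated acid, followed by intramolecular oxa-Michael addition of the neighbouring hydroxyl, should close the 2,2-dimethylpyranone ring, and the symmetry of 1 leaves no regiochemical choice.

Step 2
Reactants: 3 5,7-dihydroxy-2,2-dimethylchroman-4-one
Product: 4 5-hydroxy-7-methoxy-2,2-dimethylchroman-4-one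
Conditions: MeI (1 equiv), K2CO3, acetone, reflux
Reagents that add atoms: iodomethane, CI
Why: Williamson etherification in which the C5 hydroxyl, hydrogen-bonded to the C4 carbonyl, is far less reactive than the free C7 hydroxyl, so one equivalent of iodomethane should methylate C7 only.

Step 3
Reactants: 4 5-hydroxy-7-methoxy-2,2-dimethylchroman-4-one
Product: 5 5-(allyloxy)-7-methoxy-2,2-dimethylchroman-4-one
Conditions: allyl bromide, K2CO3, DMF, 60 °C
Reagents that add atoms: allyl bromide, C=CCBr
Why: Williamson etherification of the chelated phenol, which under the more forcing DMF/heat conditions should be alkylated cleanly because no other nucleophilic site remains.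

Step 4
Reactants: 5 5-(allyloxy)-7-methoxy-2,2-dimethylchroman-4-one
Product: 6 6-allyl-5-hydroxy-7-methoxy-2,2-dimethylchroman-4-one
Conditions: PhNEt2, 200 °C, sealed tube
Reagents that add atoms: none
Why: Aromatic Claisen ([3,3]-sigmatropic) rearrangement; of the two ortho positions only C6 carries hydrogen (C4a is quaternary), so the allyl group should be delivered to C6 and tautomerisation restores the chelated phenol.

Step 5
Reactants: 6 6-allyl-5-hydroxy-7-methoxy-2,2-dimethylchroman-4-one
Product: 7 6-allyl-7-methoxy-2,2-dimethyl-4-oxochroman-5-yl trifluoromethanesulfonate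
Conditions: Tf2O, pyridine, CH2Cl2, 0 °C to rt
Reagents that add atoms: trifluoromethanesulfonic anhydride, O=S(=O)(OS(=O)(=O)C(F)(F)F)C(F)(F)F
Why: O-Sulfonylation (triflation) of the only free hydroxyl turns the C5 oxygen into a leaving group that the ortho carbonyl activates for oxidative addition.

Step 6
Reactants: 7 6-allyl-7-methoxy-2,2-dimethyl-4-oxochroman-5-yl trifluoromethanesulfonate
Product: 8 6-allyl-7-methoxy-2,2-dimethyl-5-vinylchroman-4-one
Conditions: Bu3SnCH=CH2, Pd(PPh3)4, LiCl, 1,4-dioxane, 100 °C
Reagents that add atoms: tributyl(vinyl)stannane, C=C[Sn](CCCC)(CCCC)CCCC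
Why: Stille coupling of an aryl triflate with a vinylstannane, with chloride promoting transmetallation, should replace the C5 oxygen by the vinyl carbon under neutral conditions that leave the allyl group in place.

Step 7
Reactants: 8 6-allyl-7-methoxy-2,2-dimethyl-5-vinylchroman-4-one
Product: 9 tricyclic indene (7-methoxy-2,2-dimethylchroman-4-one with a cyclopentene fused across C5–C6 as C5–CH=CH–CH2–C6)
Conditions: second-generation Grubbs catalyst RuCl2(=CHPh)(H2IMes)(PCy3) (cat.), 1,4-benzoquinone (cat.), CH2Cl2, 40 °C
Reagents that add atoms: none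
Why: Ring-closing olefin metathesis of the vinyl and allyl groups should form the five-membered ring with loss of ethene and place the double bond on the C5 side, benzoquinone suppressing hydride-induced double-bond migration.

Step 8
Reactants: 10 3,4-dihydroxyphenylacetic acid
Product: 12 3,4-bis(tert-butyldimethylsilyloxy)phenylacetic acid, via silyl ester 11 (not isolated)
Conditions: TBSCl, imidazole, DMF, rt; then AcOH, THF–H2O, rt
Reagents that add atoms: tert-butyldimethylsilyl chloride, CC(C)(C)[Si](C)(C)Cl
Why: Exhaustive silylation followed by selective hydrolysis of the labile silyl ester, which is cleaved by aqueous acid far faster than the aryl silyl ethers.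

Step 9
Reactants: 12 3,4-bis(tert-butyldimethylsilyloxy)phenylacetic acid; 13 (2R,5R)-2,5-dimethylpyrrolidine
Product: 15 2-[3,4-bis(tert-butyldimethylsilyloxy)phenyl]-1-[(2R,5R)-2,5-dimethylpyrrolidin-1-yl]ethanone, via acid chloride 14 (not isolated)
Conditions: (COCl)2, DMF (cat.), CH2Cl2, 0 °C to rt, concentrate; then 13, Et3N, CH2Cl2, 0 °C to rt
Reagents that add atoms: none
Why: Amide formation by N-acylation with the acid chloride, the most reliable way to acylate this α,α'-disubstituted secondary amine; its two stereocentres are untouched.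

Step 10
Reactants: 15 2-[3,4-bis(tert-butyldimethylsilyloxy)phenyl]-1-[(2R,5R)-2,5-dimethylpyrrolidin-1-yl]ethanone; 9 tricyclic indene
Product: 19 cis-fused cyclobuta-indane cyclobutanone (C-d ketone; 3,4-bis(TBSO)phenyl at C-c on the convex face; C-a S; C-b R; C-c R; chromanone intact), via keteniminium triflate 16 (not isolated), via cyclobutaniminium triflate 17 (not isolated), via ketone C-c epimer mixture 18 (not isolated)
Conditions: 15 (1.5 equiv), Tf2O (1.4 equiv), ClCH2CH2Cl, −20 °C; then 9 (1.0 equiv), 2,4,6-collidine (slow addition), 80 °C; then aq NaHCO3, 80 °C; then DBU (cat.), CH2Cl2, rt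
Reagents that add atoms: water, O
Why: O-Triflation of amide 15 and collidine-induced loss of triflic acid give the aryl keteniminium 16, whose sp carbon is attacked by the homobenzylic carbon of the indene double bond of 9; the benzylic cation so formed is captured by the enamine carbon, so the cyclobutane closes by a stepwise polar [2+2] (the second bond by intramolecular enamine alkylation of the cation), and the iminium 17 is hydrolysed to the cyclobutanone. The closest known reaction type is the keteniminium–olefin [2+2] cycloaddition with amides of C2-symmetric 2,5-dimethylpyrrolidine. C-a and C-b must be cis because a four-membered ring cannot span the five-membered ring trans, and their absolute sense is set by the auxiliary, whose methyl groups block one of the two approach paths of the indene face. C-c is α to the new ketone and is set thermodynamically by DBU-mediated enolisation, which should place the aryl group on the convex face, cis to both ring-fusion hydrogens and away from ring A. The step needs regioselectivity, which the styrenic polarisation supplies (a benzylic, not a secondary alkyl, cation), and chemoselectivity of the anhydride for the amide over the chromanone carbonyl, which is secured by consuming the anhydride with a slight excess of 15 before 9 is added.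

Step 11
Reactants: 19 cis-fused cyclobuta-indane cyclobutanone
Product: 20 C-d methylene compound (exocyclic C=CH2 in place of the cyclobutanone C=O; C-a S; C-b R; C-c S)
Conditions: Ph3PCH3Br, NaN(SiMe3)2, THF, 0 °C; then 19, −78 to 0 °C
Reagents that add atoms: methyltriphenylphosphonium bromide, C[P+](c1ccccc1)(c1ccccc1)c1ccccc1.[Br-]
Why: Wittig methylenation, in which the strained cyclobutanone is far more electrophilic than the doubly oxygen-conjugated, peri-hindered chromanone carbonyl and should react alone, while any transient enolisation at C-c is harmless because that centre already has its stable configuration.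

Step 12
Reactants: 20 C-d methylene compound
Product: 21 C-d spiro-cyclopropane (C-a S; C-b R; C-c S)
Conditions: Et2Zn, CH2I2, ClCH2CH2Cl, 0 °C to rt
Reagents that add atoms: diiodomethane, ICI
Why: Simmons–Smith cyclopropanation (diethylzinc variant) of the only alkene; the spiro carbon carries two identical CH2 groups, so no stereocentre arises.

Step 13
Reactants: 21 C-d spiro-cyclopropane
Product: 22 C-d gem-dimethyl chromanone (C-a S; C-b R; C-c S)
Conditions: H2 (3 atm), PtO2, EtOAc–AcOH, rt
Reagents that add atoms: none
Why: Catalytic hydrogenolysis of the cyclopropane at its least hindered CH2–CH2 bond should turn the spiro ring into the two methyl groups, while the aryl silyl ethers are inert and the vinylogous-ester chromanone carbonyl is the least reducible type of aryl ketone.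

Step 14
Reactants: 22 C-d gem-dimethyl chromanone
Product: 24 bis-TBS ether of the target (2,2-dimethyl-2H-chromene), via chroman-4-ol 23 (not isolated)
Conditions: NaBH4, MeOH–THF, 0 °C; then p-TsOH·H2O (cat.), PhMe, 60 °C
Reagents that add atoms: none
Why: Hydride reduction of the ketone followed by acid-catalysed E1 dehydration through a benzylic cation stabilised by the ortho and para oxygens should give the chromene; the C4 stereocentre of 23 is formed as a mixture and destroyed again.

Step 15
Reactants: 24 bis-TBS ether of the target
Product: 25 CNP0207533.1 (target; C-a S; C-b R; C-c S)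
Conditions: Bu4NF, AcOH, THF, 0 °C, degassed
Reagents that add atoms: none
Why: Fluoride-mediated cleavage of the two aryl silyl ethers, buffered with acetic acid so that no oxidisable catecholate builds up, should leave the chromene, the methyl ether and the cyclobutane untouched.

**Compound list**

1 | phloroglucinol | Oc1cc(O)cc(O)c1 | starting material
2 | 3,3-dimethylacrylic acid | CC(C)=CC(=O)O | starting material
3 | 5,7-dihydroxy-2,2-dimethylchroman-4-one | CC1(C)CC(=O)c2c(O)cc(O)cc2O1 | intermediate
4 | 5-hydroxy-7-methoxy-2,2-dimethylchroman-4-one | CC1(C)CC(=O)c2c(O)cc(OC)cc2O1 | intermediate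
5 | 5-(allyloxy)-7-methoxy-2,2-dimethylchroman-4-one | CC1(C)CC(=O)c2c(OCC=C)cc(OC)cc2O1 | intermediate
6 | 6-allyl-5-hydroxy-7-methoxy-2,2-dimethylchroman-4-one | CC1(C)CC(=O)c2c(O)c(CC=C)c(OC)cc2O1 | intermediate
7 | 6-allyl-7-methoxy-2,2-dimethyl-4-oxochroman-5-yl trifluoromethanesulfonate | CC1(C)CC(=O)c2c(OS(=O)(=O)C(F)(F)F)c(CC=C)c(OC)cc2O1 | intermediate
8 | 6-allyl-7-methoxy-2,2-dimethyl-5-vinylchroman-4-one | CC1(C)CC(=O)c2c(C=C)c(CC=C)c(OC)cc2O1 | intermediate
9 | tricyclic indene: 7-methoxy-2,2-dimethylchroman-4-one with cyclopentene fused across C5–C6, double bond attached to C5 | COc1cc2OC(C)(C)CC(=O)c2c2C=CCc12 | intermediate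
10 | 3,4-dihydroxyphenylacetic acid | OC(=O)Cc1ccc(O)c(O)c1 | starting material
11 | tert-butyldimethylsilyl 3,4-bis(tert-butyldimethylsilyloxy)phenylacetate | CC(C)(C)[Si](C)(C)OC(=O)Cc1ccc(O[Si](C)(C)C(C)(C)C)c(O[Si](C)(C)C(C)(C)C)c1 | intermediate
12 | 3,4-bis(tert-butyldimethylsilyloxy)phenylacetic acid | OC(=O)Cc1ccc(O[Si](C)(C)C(C)(C)C)c(O[Si](C)(C)C(C)(C)C)c1 | intermediate
13 | (2R,5R)-2,5-dimethylpyrrolidine | C[C@@H]1CC[C@@H](C)N1 | starting material
14 | 3,4-bis(tert-butyldimethylsilyloxy)phenylacetyl chloride | ClC(=O)Cc1ccc(O[Si](C)(C)C(C)(C)C)c(O[Si](C)(C)C(C)(C)C)c1 | intermediate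
15 | 2-[3,4-bis(tert-butyldimethylsilyloxy)phenyl]-1-[(2R,5R)-2,5-dimethylpyrrolidin-1-yl]ethanone | O=C(Cc1ccc(O[Si](C)(C)C(C)(C)C)c(O[Si](C)(C)C(C)(C)C)c1)N1[C@H](C)CC[C@H]1C | intermediate
16 | (2R,5R)-1-[2-(3,4-bis(TBSO)phenyl)ethenylidene]-2,5-dimethylpyrrolidinium triflate (keteniminium) | C(=C=[N+]1[C@H](C)CC[C@H]1C)c1ccc(O[Si](C)(C)C(C)(C)C)c(O[Si](C)(C)C(C)(C)C)c1.[O-]S(=O)(=O)C(F)(F)F | intermediate
17 | cyclobutaniminium triflate: cis-fused [2+2] adduct with the (2R,5R)-pyrrolidinium at C-d (C-a S; C-b R; C-c as formed, unassigned) | COc1cc2c(c3c1C[C@H]1[C@@H]3C(c3ccc(O[Si](C)(C)C(C)(C)C)c(O[Si](C)(C)C(C)(C)C)c3)C1=[N+]1[C@H](C)CC[C@H]1C)C(=O)CC(C)(C)O2.[O-]S(=O)(=O)C(F)(F)F | intermediate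
18 | cis-fused cyclobutanone as mixture of C-c epimers (C-a S; C-b R) | COc1cc2c(c3c1C[C@H]1[C@@H]3C(c3ccc(O[Si](C)(C)C(C)(C)C)c(O[Si](C)(C)C(C)(C)C)c3)C1=O)C(=O)CC(C)(C)O2 | intermediate
19 | cis-fused cyclobuta-indane cyclobutanone, aryl at C-c on the convex face, cis to both ring-fusion hydrogens (C-a S; C-b R; C-c R) | COc1cc2c(c3c1C[C@H]1[C@@H]3[C@H](c3ccc(O[Si](C)(C)C(C)(C)C)c(O[Si](C)(C)C(C)(C)C)c3)C1=O)C(=O)CC(C)(C)O2 | intermediate
20 | C-d methylene compound (C-a S; C-b R; C-c S) | COc1cc2c(c3c1C[C@H]1[C@@H]3[C@H](c3ccc(O[Si](C)(C)C(C)(C)C)c(O[Si](C)(C)C(C)(C)C)c3)C1=C)C(=O)CC(C)(C)O2 | intermediate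
21 | C-d spiro-cyclopropane (C-a S; C-b R; C-c S) | COc1cc2c(c3c1C[C@H]1[C@@H]3[C@H](c3ccc(O[Si](C)(C)C(C)(C)C)c(O[Si](C)(C)C(C)(C)C)c3)C14CC4)C(=O)CC(C)(C)O2 | intermediate
22 | C-d gem-dimethyl chromanone (C-a S; C-b R; C-c S) | COc1cc2c(c3c1C[C@H]1[C@@H]3[C@H](c3ccc(O[Si](C)(C)C(C)(C)C)c(O[Si](C)(C)C(C)(C)C)c3)C1(C)C)C(=O)CC(C)(C)O2 | intermediate
23 | corresponding chroman-4-ol, mixture of C4 epimers (C-a S; C-b R; C-c S) | COc1cc2c(c3c1C[C@H]1[C@@H]3[C@H](c3ccc(O[Si](C)(C)C(C)(C)C)c(O[Si](C)(C)C(C)(C)C)c3)C1(C)C)C(O)CC(C)(C)O2 | intermediate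
24 | bis-TBS ether of the target, 2,2-dimethyl-2H-chromene (C-a S; C-b R; C-c S) | COc1cc2c(c3c1C[C@H]1[C@@H]3[C@H](c3ccc(O[Si](C)(C)C(C)(C)C)c(O[Si](C)(C)C(C)(C)C)c3)C1(C)C)C=CC(C)(C)O2 | intermediate
25 | CNP0207533.1 (C-a S; C-b R; C-c S; cis ring fusion, catechol ring cis to both ring-fusion hydrogens) | COc1cc2c(c3c1C[C@H]1[C@@H]3[C@H](c3ccc(O)c(O)c3)C1(C)C)C=CC(C)(C)O2 | target

**Step count and risks**

Total: 15 steps. Longest linear sequence: 13 steps (steps 1–7 and 10–15); the amide branch (steps 8–9) has 2 steps.

Steps most likely to fail: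

1. Step 10. The hindered chiral keteniminium may add slowly to a styrenic bond that is deactivated by the ortho acyl group, so that proton loss from the benzylic cation competes with ring closure, or the auxiliary may discriminate poorly between the two indene faces. The fallback gives up auxiliary control in favour of a more reactive achiral keteniminium and a resolution. It sets out from acid 12 (through its chloride 14) and indene 9. The chloride is condensed with dimethylamine to give N,N-dimethyl-2-[3,4-bis(TBSO)phenyl]acetamide F1. Tf2O and collidine convert it into the unhindered N,N-dimethylketeniminium triflate F2, which adds to 9 to give the racemic cyclobutaniminium triflate F3. Hydrolysis and DBU equilibration as in step 10 give the racemic cis-fused convex-aryl ketone, and preparative chromatography on a chiral stationary phase removes the mirror-image ketone F4, so the route is rejoined at 19.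

2. Step 13. The slow cyclopropane hydrogenolysis may be overtaken by reduction of the chromanone carbonyl (and then loss of the benzylic oxygen) or by saturation of an arene. The fallback sets out from 20, bypasses steps 12 and 13 and returns at 22 by radical hydromethylation. With Fe(acac)3 and PhSiH3 in THF–MeOH, hydrogen-atom transfer to the methylene carbon gives the tertiary cyclobutyl radical. This radical adds to formaldehyde N-(octylsulfonyl)hydrazone (made in the flask from octane-1-sulfonohydrazide and aqueous formaldehyde) to give the N'-alkyl octanesulfonohydrazide F5. Warming in MeOH at 60 °C expels octanesulfinic acid and dinitrogen and leaves the second methyl group of 22. No hydrogenation catalyst is involved, so ketone and arenes are not at risk.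

3. Step 11. The basic ylide may enolise the α-aryl cyclobutanone instead of adding to it, or olefinate the chromanone carbonyl as well. The fallback sets out from 19 and returns at 20 by a Peterson olefination. The non-basic organocerium reagent from Me3SiCH2MgCl and CeCl3 (THF, −78 °C) adds to the strained cyclobutanone carbonyl only and gives the β-hydroxysilane F6. Catalytic p-TsOH in CH2Cl2 then eliminates trimethylsilanol to form the exocyclic alkene.

**Further compounds**

F1 | step 10 | N,N-dimethyl-2-[3,4-bis(tert-butyldimethylsilyloxy)phenyl]acetamide | CN(C)C(=O)Cc1ccc(O[Si](C)(C)C(C)(C)C)c(O[Si](C)(C)C(C)(C)C)c1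
F2 | step 10 | N-[2-(3,4-bis(TBSO)phenyl)ethenylidene]-N-methylmethanaminium triflate (keteniminium) | C[N+](C)=C=Cc1ccc(O[Si](C)(C)C(C)(C)C)c(O[Si](C)(C)C(C)(C)C)c1.[O-]S(=O)(=O)C(F)(F)F
F3 | step 10 | racemic cis-fused N,N-dimethylcyclobutaniminium triflate (one enantiomer drawn; C-c as formed) | COc1cc2c(c3c1C[C@H]1[C@@H]3C(c3ccc(O[Si](C)(C)C(C)(C)C)c(O[Si](C)(C)C(C)(C)C)c3)C1=[N+](C)C)C(=O)CC(C)(C)O2.[O-]S(=O)(=O)C(F)(F)F
F4 | step 10 | mirror image of ketone 19 (C-a R; C-b S; C-c S) | COc1cc2c(c3c1C[C@@H]1[C@H]3[C@@H](c3ccc(O[Si](C)(C)C(C)(C)C)c(O[Si](C)(C)C(C)(C)C)c3)C1=O)C(=O)CC(C)(C)O2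
F5 | step 13 | N'-alkyl octane-1-sulfonohydrazide: C-d bearing CH3 and CH2NHNHSO2C8H17, mixture at C-d (C-a S; C-b R; C-c R) | COc1cc2c(c3c1C[C@H]1[C@@H]3[C@H](c3ccc(O[Si](C)(C)C(C)(C)C)c(O[Si](C)(C)C(C)(C)C)c3)C1(C)CNNS(=O)(=O)CCCCCCCC)C(=O)CC(C)(C)O2
F6 | step 11 | β-hydroxysilane: C-d bearing OH and CH2SiMe3, carbinol configuration unassigned (C-a S; C-b R; C-c R) | COc1cc2c(c3c1C[C@H]1[C@@H]3[C@H](c3ccc(O[Si](C)(C)C(C)(C)C)c(O[Si](C)(C)C(C)(C)C)c3)C1(O)C[Si](C)(C)C)C(=O)CC(C)(C)O2
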